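**Plan**

Locants: ring A is the arene and ring B the pyran (O1, C2, C3, C4, C4a, C8a); the side chain is C1'–C13'. Retrosynthetic cuts, in order: O–Si, C5'–C6' (allyl/vinyl coupling), the C3=C4 unsaturation (back to a chroman), C3'=C4' (Wittig), C2'–C3' (one-carbon homologation), and last C1'–C2' together with O1–C2.
Feature used: C2 of ring B carries O1, CH3, C3 and C1'H2. This pattern results when the ring A phenol oxygen adds to the inner carbon of a CH2=C(CH3)CH2CH2–aryl unit and the outer CH2, now C1', takes up one carbon (C2') from CO.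
Forward: five steps turn 2-methylhydroquinone into the alkenylphenol, and step 6 closes ring B and makes the first chain bond. The chain then grows to the (E)-enoate on the sturdy chroman, ring B is dehydrogenated at that stage, and the derived allylic bromide is joined to the C6'–C13' stannane before desilylation.
Stereochemistry: C2 comes from enantioface selection by a chiral palladium catalyst (step 6). C8' comes from Sharpless epoxidation of geraniol, and its C–O bond is kept throughout. 3'E comes from a stabilised ylide and 6'E from syn-hydrostannation.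

Key step: step 6

Assumption: the sense of induction is carried over from simpler 2-(3-methylbut-3-enyl)phenols, where the (S,S) ligand leads to (S)-configured 2-methylchroman-2-ylacetates. The (R,R) ligand, (R)-2,2'-bis[(4R)-4-benzyl-4,5-dihydrooxazol-2-yl]-1,1'-binaphthyl = (R,R)-Bn-BOXAX, is therefore used; it is made separately by copper-mediated coupling of the 1-bromo-2-naphthyl oxazoline of (R)-phenylalaninol and is not counted.
Abbreviation: TBS = tert-butyldimethylsilyl.

**Step 1**
Reactants: 1 2-methylhydroquinone (2-methylbenzene-1,4-diol)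
Product: 2 4-(TBS-oxy)-2-methylphenol
Conditions: TBSCl (1.0 equiv), imidazole, CH2Cl2/DMF, 0 °C
Reagents that add atoms: tert-butyldimethylsilyl chloride, CC(C)(C)[Si](C)(C)Cl
Why: Imidazole-promoted O-silylation is governed by steric access, so one equivalent of the bulky chlorosilane should take the hydroxyl flanked by two ring hydrogens in preference to the one next to the methyl group, and the regioisomer and the bis-ether are removable by chromatography.

**Step 2**
Reactants: 2 4-(TBS-oxy)-2-methylphenol
Product: 3 5-(TBS-oxy)-2-hydroxy-3-methylbenzaldehyde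
Conditions: MgCl2, Et3N, (CH2O)n, MeCN, reflux; then 1 M HCl
Reagents that add atoms: paraformaldehyde (source of formaldehyde), C=O
Why: Casnati–Skattebøl ortho-formylation, in which the magnesium phenoxide delivers coordinated formaldehyde only to a carbon ortho to oxygen (here the single free one) and a second formaldehyde accepts the hydride from the resulting benzylic alkoxide.

**Step 3**
Reactants: 3 5-(TBS-oxy)-2-hydroxy-3-methylbenzaldehyde; 4 1-(triphenylphosphoranylidene)propan-2-one
Product: 5 (3E)-4-[5-(TBS-oxy)-2-hydroxy-3-methylphenyl]but-3-en-2-one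
Conditions: toluene, 80 °C
Reagents that add atoms: none
Why: Wittig olefination by a ketone-stabilised ylide, which is too weakly basic to be quenched by the phenol and gives the (E)-enone under thermodynamic control.

**Step 4**
Reactants: 5 (3E)-4-[5-(TBS-oxy)-2-hydroxy-3-methylphenyl]but-3-en-2-one
Product: 6 4-[5-(TBS-oxy)-2-hydroxy-3-methylphenyl]butan-2-one
Conditions: H2 (1 atm), 10% Pd/C, EtOAc, rt
Reagents that add atoms: none
Why: Catalytic hydrogenation saturates the conjugated C=C bond far faster than it touches the ketone, the arene or the aryl silyl ether, and the ring-chain equilibrium of the product with its cyclic hemiketal is of no consequence for the next step.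

**Step 5**
Reactants: 6 4-[5-(TBS-oxy)-2-hydroxy-3-methylphenyl]butan-2-one
Product: 7 4-(TBS-oxy)-2-methyl-6-(3-methylbut-3-enyl)phenol
Conditions: MePPh3Br (3 equiv), n-BuLi (3 equiv), THF, 0 °C → rt
Reagents that add atoms: methyltriphenylphosphonium bromide, C[P+](c1ccccc1)(c1ccccc1)c1ccccc1.[Br-]
Why: Wittig methylenation with excess ylide, the first equivalent of which forms the phenoxide and so keeps the substrate in its open keto form while the remainder converts the ketone into the 1,1-disubstituted alkene.

**Step 6**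
Reactants: 7 4-(TBS-oxy)-2-methyl-6-(3-methylbut-3-enyl)phenol
Product: 8 methyl 2-[(2R)-6-(TBS-oxy)-2,8-dimethylchroman-2-yl]acetate
Conditions: Pd(OCOCF3)2 (5 mol %), (R,R)-Bn-BOXAX (20 mol %), p-benzoquinone (4 equiv), CO (1 atm), MeOH, rt
Reagents that add atoms: carbon monoxide, [C-]#[O+]; methanol, CO
Why: The cationic complex of divalent palladium with the twofold-symmetric bis(oxazolinyl)binaphthyl ligand binds one face of the 1,1-disubstituted alkene, the phenol oxygen adds to the inner carbon (O1–C2) and palladium ends on the terminal CH2 (C1'). Because the only β-carbon, C2, is quaternary, β-hydride elimination is impossible, so the primary alkylpalladium species lasts long enough to insert CO, methanol cleaves the acylpalladium species (C1'–C2' is thereby in place), and p-benzoquinone returns zerovalent palladium to the divalent state. The closest known reaction type is this same enantioselective domino Wacker/carbonylation/methoxylation of 2-(3-methylbut-3-enyl)phenols, which includes 4-alkoxyphenols bearing an ortho methyl group. Ring B closes in the 6-exo-trig mode. The single new stereocentre C2 is controlled by the ligand pocket, which tells the methyl side of the bound alkene from the CH2–Pd side, and the (R,R) ligand should give (R)-8, the spatial arrangement of the target. The step needs inner-carbon (Markovnikov) attack rather than 7-endo closure, which the polarisation of the 1,1-disubstituted alkene and the short tether secure, and it needs the phenol to outrun methanol as nucleophile and the arene to resist the quinone oxidant, which intramolecularity and the silyl cap on the second oxygen secure.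

**Step 7**
Reactants: 8 methyl 2-[(2R)-6-(TBS-oxy)-2,8-dimethylchroman-2-yl]acetate
Product: 9 2-[(2R)-6-(TBS-oxy)-2,8-dimethylchroman-2-yl]acetaldehyde
Conditions: iBu2AlH (1.1 equiv), toluene, −78 °C; MeOH, aq. potassium sodium tartrate
Reagents that add atoms: none
Why: Partial reduction of an ester by iBu2AlH, whose tetrahedral aluminium hemiacetal persists at −78 °C and releases the aldehyde only on quenching, under non-basic conditions that leave the β-aryloxy stereocentre C2 untouched.

**Step 8**
Reactants: 9 2-[(2R)-6-(TBS-oxy)-2,8-dimethylchroman-2-yl]acetaldehyde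
Product: 11 3-[(2R)-6-(TBS-oxy)-2,8-dimethylchroman-2-yl]propanal, via methyl enol ether 10 (not isolated)
Conditions: MeOCH2PPh3Cl, NaN(SiMe3)2, THF, −78 → 0 °C; then 2 M aq. HCl, rt
Reagents that add atoms: (methoxymethyl)triphenylphosphonium chloride, COC[P+](c1ccccc1)(c1ccccc1)c1ccccc1.[Cl-]; water, O
Why: Wittig methoxymethylenation followed by acid hydrolysis of the enol ether (one-carbon aldehyde homologation), in which carbonyl addition of the non-stabilised ylide to a chroman-2-ylacetaldehyde at low temperature outruns enolisation, so that retro-oxa-Michael opening at C2 is not expected, and the saturated chroman and the aryl silyl ether tolerate the dilute acid.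

**Step 9**
Reactants: 11 3-[(2R)-6-(TBS-oxy)-2,8-dimethylchroman-2-yl]propanal
Product: 12 ethyl (2E)-5-[(2S)-6-(TBS-oxy)-2,8-dimethylchroman-2-yl]-2-methylpent-2-enoate (same spatial arrangement at C2; the descriptor changes through CIP ranking only)
Conditions: Ph3P=C(CH3)CO2Et, CH2Cl2, rt → 40 °C
Reagents that add atoms: ethyl 2-(triphenylphosphoranylidene)propanoate, CCOC(=O)C(C)=P(c1ccccc1)(c1ccccc1)c1ccccc1
Why: Wittig olefination with an α-methyl ester-stabilised ylide, which gives the (E)-trisubstituted enoate (3'E) and does not affect the now remote C2.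

**Step 10**
Reactants: 12 ethyl (2E)-5-[(2S)-6-(TBS-oxy)-2,8-dimethylchroman-2-yl]-2-methylpent-2-enoate
Product: 13 ethyl (2E)-5-[(2S)-6-(TBS-oxy)-2,8-dimethyl-2H-chromen-2-yl]-2-methylpent-2-enoate
Conditions: DDQ (1.5 equiv), toluene, 90 °C, dark
Reagents that add atoms: none
Why: DDQ dehydrogenation of a chroman, in which hydride abstraction from benzylic C4 gives a cation stabilised by O1 through C8a and loss of a C3 proton gives the 2H-chromene with C2 as a spectator, placed here because the only other alkene is an electron-poor enoate that resists DDQ and because the acid- and light-sensitive chromene then has to survive only four mild steps.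

**Step 11**
Reactants: 13 ethyl (2E)-5-[(2S)-6-(TBS-oxy)-2,8-dimethyl-2H-chromen-2-yl]-2-methylpent-2-enoate
Product: 14 (2E)-5-[(2S)-6-(TBS-oxy)-2,8-dimethyl-2H-chromen-2-yl]-2-methylpent-2-en-1-ol
Conditions: iBu2AlH (2.5 equiv), CH2Cl2, −78 °C; aq. potassium sodium tartrate
Reagents that add atoms: none
Why: 1,2-Reduction of the α,β-unsaturated ester by excess iBu2AlH, which leaves the styrene-type C3=C4 bond, the aryl silyl ether and the alkene geometry intact.

**Step 12**
Reactants: 14 (2E)-5-[(2S)-6-(TBS-oxy)-2,8-dimethyl-2H-chromen-2-yl]-2-methylpent-2-en-1-ol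
Product: 15 (2S)-2-[(3E)-5-bromo-4-methylpent-3-enyl]-6-(TBS-oxy)-2,8-dimethyl-2H-chromene
Conditions: CBr4, PPh3, CH2Cl2, −20 → 0 °C
Reagents that add atoms: carbon tetrabromide, BrC(Br)(Br)Br
Why: Appel bromination, an SN2 displacement of the primary allylic oxyphosphonium ion under essentially neutral conditions that avoids allylic transposition and E/Z scrambling.

**Step 13**
Reactants: 16 geraniol
Product: 17 (2S,3S)-2,3-epoxygeraniol, [(2S,3S)-3-methyl-3-(4-methylpent-3-enyl)oxiran-2-yl]methanol
Conditions: Ti(OiPr)4 (5 mol %), L-(+)-diethyl tartrate (7 mol %), tBuOOH, 4 Å MS, CH2Cl2, −20 °C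
Reagents that add atoms: tert-butyl hydroperoxide, CC(C)(C)OO
Why: Sharpless asymmetric epoxidation, in which the titanium tartrate complex binds the allylic alcohol so that only the 2,3-alkene reacts, and L-(+)-diethyl tartrate directs oxygen to the face that gives the (2S,3S)-epoxide, whose C3 becomes C8' of the target.

**Step 14**
Reactants: 17 (2S,3S)-2,3-epoxygeraniol
Product: 18 (2S,3R)-3-(chloromethyl)-2-methyl-2-(4-methylpent-3-enyl)oxirane
Conditions: PPh3, CCl4, NaHCO3, reflux
Reagents that add atoms: carbon tetrachloride, ClC(Cl)(Cl)Cl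
Why: Appel chlorination at the primary carbon under bicarbonate buffering, which leaves the trisubstituted epoxide and both stereocentres untouched (the descriptor of the CH carbon changes for ranking reasons only).

**Step 15**
Reactants: 18 (2S,3R)-3-(chloromethyl)-2-methyl-2-(4-methylpent-3-enyl)oxirane
Product: 19 (3S)-3,7-dimethyloct-6-en-1-yn-3-ol
Conditions: n-BuLi (3.5 equiv), THF, −78 °C; aq. NH4Cl
Reagents that add atoms: none
Why: Base-induced double elimination of a 2,3-epoxy chloride to a propargylic alcohol, in which lithiation next to chlorine opens the epoxide by β-elimination and a second loss of HCl gives the alkyne, and since the bond from the tertiary carbon to oxygen is never broken the carbinol keeps its (S) configuration.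

**Step 16**
Reactants: 19 (3S)-3,7-dimethyloct-6-en-1-yn-3-ol
Product: 20 (1E,3S)-3,7-dimethyl-1-(tributylstannyl)octa-1,6-dien-3-ol
Conditions: Bu3SnH, PdCl2(PPh3)2 (2 mol %), THF, 0 °C → rt
Reagents that add atoms: tributyltin hydride, CCCC[SnH](CCCC)CCCC
Why: Palladium-catalysed hydrostannation, a syn addition of H and SnBu3 in which the bulky tertiary carbinol centre sends tin to the terminal carbon and thus gives the (E)-β-stannyl allylic alcohol (6'E).

**Step 17**
Reactants: 15 (2S)-2-[(3E)-5-bromo-4-methylpent-3-enyl]-6-(TBS-oxy)-2,8-dimethyl-2H-chromene; 20 (1E,3S)-3,7-dimethyl-1-(tributylstannyl)octa-1,6-dien-3-ol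
Product: 21 (2S)-6-(TBS-oxy)-2-[(3E,6E,8S)-8-hydroxy-4,8,12-trimethyltrideca-3,6,11-trienyl]-2,8-dimethyl-2H-chromene
Conditions: Pd2(dba)3 (2.5 mol %), AsPh3 (10 mol %), THF/NMP, rt → 40 °C, dark
Reagents that add atoms: none
Why: Stille coupling of an allylic bromide with an alkenylstannane, in which oxidative addition gives an η3-allylpalladium species and transmetalation and reductive elimination join the vinyl carbon to the less hindered CH2 terminus (C5'–C6') with retention of both alkene geometries, the free tertiary alcohol being tolerated.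

**Step 18**
Reactants: 21 (2S)-6-(TBS-oxy)-2-[(3E,6E,8S)-8-hydroxy-4,8,12-trimethyltrideca-3,6,11-trienyl]-2,8-dimethyl-2H-chromene
Product: 22 (2S)-2-[(3E,6E,8S)-8-hydroxy-4,8,12-trimethyltrideca-3,6,11-trienyl]-2,8-dimethyl-2H-chromen-6-ol (CNP0155965.1)
Conditions: Bu4NF, AcOH (1:1), THF, 0 °C
Reagents that add atoms: none
Why: Fluoride-induced cleavage of the aryl silyl ether, driven by the Si–F bond and buffered with acetic acid so that the oxidation-prone chromenol is never present as phenoxide and the tertiary allylic alcohol and the skipped diene see neither strong acid nor strong base.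

**Compound list**

1 | 2-methylhydroquinone | Cc1cc(O)ccc1O | starting material
2 | 4-(TBS-oxy)-2-methylphenol | Cc1cc(O[Si](C)(C)C(C)(C)C)ccc1O | intermediate
3 | 5-(TBS-oxy)-2-hydroxy-3-methylbenzaldehyde | Cc1cc(O[Si](C)(C)C(C)(C)C)cc(C=O)c1O | intermediate
4 | 1-(triphenylphosphoranylidene)propan-2-one | CC(=O)C=P(c1ccccc1)(c1ccccc1)c1ccccc1 | starting material
5 | (3E)-4-[5-(TBS-oxy)-2-hydroxy-3-methylphenyl]but-3-en-2-one | CC(=O)/C=C/c1cc(O[Si](C)(C)C(C)(C)C)cc(C)c1O | intermediate
6 | 4-[5-(TBS-oxy)-2-hydroxy-3-methylphenyl]butan-2-one | CC(=O)CCc1cc(O[Si](C)(C)C(C)(C)C)cc(C)c1O | intermediate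
7 | 4-(TBS-oxy)-2-methyl-6-(3-methylbut-3-enyl)phenol | C=C(C)CCc1cc(O[Si](C)(C)C(C)(C)C)cc(C)c1O | intermediate
8 | methyl 2-[(2R)-6-(TBS-oxy)-2,8-dimethylchroman-2-yl]acetate | COC(=O)C[C@@]1(C)CCc2cc(O[Si](C)(C)C(C)(C)C)cc(C)c2O1 | intermediate
9 | 2-[(2R)-6-(TBS-oxy)-2,8-dimethylchroman-2-yl]acetaldehyde | O=CC[C@@]1(C)CCc2cc(O[Si](C)(C)C(C)(C)C)cc(C)c2O1 | intermediate
10 | (2R)-6-(TBS-oxy)-2-(3-methoxyprop-2-enyl)-2,8-dimethylchroman, E/Z mixture | COC=CC[C@@]1(C)CCc2cc(O[Si](C)(C)C(C)(C)C)cc(C)c2O1 | intermediate
11 | 3-[(2R)-6-(TBS-oxy)-2,8-dimethylchroman-2-yl]propanal | O=CCC[C@@]1(C)CCc2cc(O[Si](C)(C)C(C)(C)C)cc(C)c2O1 | intermediate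
12 | ethyl (2E)-5-[(2S)-6-(TBS-oxy)-2,8-dimethylchroman-2-yl]-2-methylpent-2-enoate | CCOC(=O)/C(C)=C/CC[C@@]1(C)CCc2cc(O[Si](C)(C)C(C)(C)C)cc(C)c2O1 | intermediate
13 | ethyl (2E)-5-[(2S)-6-(TBS-oxy)-2,8-dimethyl-2H-chromen-2-yl]-2-methylpent-2-enoate | CCOC(=O)/C(C)=C/CC[C@@]1(C)C=Cc2cc(O[Si](C)(C)C(C)(C)C)cc(C)c2O1 | intermediate
14 | (2E)-5-[(2S)-6-(TBS-oxy)-2,8-dimethyl-2H-chromen-2-yl]-2-methylpent-2-en-1-ol | OC/C(C)=C/CC[C@@]1(C)C=Cc2cc(O[Si](C)(C)C(C)(C)C)cc(C)c2O1 | intermediate
15 | (2S)-2-[(3E)-5-bromo-4-methylpent-3-enyl]-6-(TBS-oxy)-2,8-dimethyl-2H-chromene | BrC/C(C)=C/CC[C@@]1(C)C=Cc2cc(O[Si](C)(C)C(C)(C)C)cc(C)c2O1 | intermediate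
16 | geraniol | CC(C)=CCC/C(C)=C/CO | starting material
17 | (2S,3S)-2,3-epoxygeraniol | CC(C)=CCC[C@]1(C)O[C@H]1CO | intermediate
18 | (2S,3R)-3-(chloromethyl)-2-methyl-2-(4-methylpent-3-enyl)oxirane | CC(C)=CCC[C@]1(C)O[C@H]1CCl | intermediate
19 | (3S)-3,7-dimethyloct-6-en-1-yn-3-ol | CC(C)=CCC[C@](C)(O)C#C | intermediate
20 | (1E,3S)-3,7-dimethyl-1-(tributylstannyl)octa-1,6-dien-3-ol | CC(C)=CCC[C@](C)(O)/C=C/[Sn](CCCC)(CCCC)CCCC | intermediate
21 | (2S)-6-(TBS-oxy)-2-[(3E,6E,8S)-8-hydroxy-4,8,12-trimethyltrideca-3,6,11-trienyl]-2,8-dimethyl-2H-chromene | CC(C)=CCC[C@](C)(O)/C=C/C/C(C)=C/CC[C@@]1(C)C=Cc2cc(O[Si](C)(C)C(C)(C)C)cc(C)c2O1 | intermediate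
22 | (2S)-2-[(3E,6E,8S)-8-hydroxy-4,8,12-trimethyltrideca-3,6,11-trienyl]-2,8-dimethyl-2H-chromen-6-ol | CC(C)=CCC[C@](C)(O)/C=C/C/C(C)=C/CC[C@@]1(C)C=Cc2cc(O)cc(C)c2O1 | target

Total step count: 18. Longest linear sequence: 14 (steps 1–12, 17 and 18, from 2-methylhydroquinone).

**Steps most likely to fail**

**Step 10 (dehydrogenation).**
- Hydride abstraction at C4 may be too slow, since the 6-silyloxy group is meta to C4a and only O1 assists.
- Attack at the 8-methyl group could then take over, as could loss of the silyl ether with over-oxidation of ring A.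
- The C2 configuration could also erode through reversible electrocyclic opening of ring B at the reaction temperature.

The fallback installs the alkene by oxygenation and elimination instead of hydride abstraction, and sets out from 8. Benzylic oxidation with Mn(OAc)3·2H2O (cat.) and tBuOOH in warm EtOAc should give methyl 2-[(2R)-6-(TBS-oxy)-2,8-dimethyl-4-oxochroman-2-yl]acetate F1. Luche reduction (NaBH4, CeCl3·7H2O, MeOH, low temperature) gives the chroman-4-ol ester F2 as C4 epimers, both of which are usable. Catalytic pTsOH in warm toluene dehydrates it to the chromene ester F3. That ester is taken through the operations of steps 7 to 9: iBu2AlH gives the chromenylacetaldehyde F4, methoxymethylenation gives the chromene enol ether F5, and hydrolysis with pyridinium tosylate in wet acetone gives the chromenylpropanal F6. The stabilised Wittig reaction then brings the material back to the route at 13.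

**Step 17 (allyl/vinyl coupling).**
- Slow transmetalation would let the η3-allylpalladium species decay by β-hydride loss or homocoupling.
- The γ-hydroxy stannane may suffer protodestannylation.
- The skipped diene may drift into conjugation.
- Zerovalent palladium could ionise the allylic C2–O1 bond of ring B and erode the C2 configuration.

The fallback makes the same C5'–C6' bond at the alkyne oxidation level without tin or palladium, and sets out from 19 and 15. Compound 19 is turned into its bis(bromomagnesium) salt with EtMgBr (2 equiv) in THF. With CuBr·SMe2 (cat.) it is alkylated at the alkynyl carbon by 15 to give the skipped enynol F7. Hydroxyl-directed trans-hydroalumination with NaAlH2(OCH2CH2OMe)2 in THF, followed by protonolysis, sets the (E)-alkene and comes back to the route at 21.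

**Step 6 (domino cyclisation).** Facial selection at the alkene may be insufficient for this particular substitution pattern, which would pass a scalemic C2 on to every later compound.

The fallback separates ring closure from stereocontrol and sets out from 7.
- The same carbonylative cyclisation, run with the racemic ligand, gives the racemic chromanylacetate F8.
- LiOH in aqueous THF/MeOH under nitrogen cleaves both the ester and the aryl silyl ether to the racemic hydroxy acid F9.
- Fractional crystallisation with (R)-1-phenylethylamine, a resolving agent established for chroman-2-ylacetic acids, gives the ammonium salt F10.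
- Acidification frees the (R)-hydroxy acid F11.
- Fischer esterification (MeOH, cat. H2SO4) gives the (R)-hydroxy ester F12, and TBSCl/imidazole brings it back to the route at 8.

**Further compounds**

F1 | step 10 | methyl 2-[(2R)-6-(TBS-oxy)-2,8-dimethyl-4-oxochroman-2-yl]acetate | COC(=O)C[C@@]1(C)CC(=O)c2cc(O[Si](C)(C)C(C)(C)C)cc(C)c2O1
F2 | step 10 | methyl 2-[(2R)-6-(TBS-oxy)-4-hydroxy-2,8-dimethylchroman-2-yl]acetate, C4 epimers | COC(=O)C[C@@]1(C)CC(O)c2cc(O[Si](C)(C)C(C)(C)C)cc(C)c2O1
F3 | step 10 | methyl 2-[(2S)-6-(TBS-oxy)-2,8-dimethyl-2H-chromen-2-yl]acetate | COC(=O)C[C@@]1(C)C=Cc2cc(O[Si](C)(C)C(C)(C)C)cc(C)c2O1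
F4 | step 10 | 2-[(2S)-6-(TBS-oxy)-2,8-dimethyl-2H-chromen-2-yl]acetaldehyde | O=CC[C@@]1(C)C=Cc2cc(O[Si](C)(C)C(C)(C)C)cc(C)c2O1
F5 | step 10 | (2S)-6-(TBS-oxy)-2-(3-methoxyprop-2-enyl)-2,8-dimethyl-2H-chromene, E/Z mixture | COC=CC[C@@]1(C)C=Cc2cc(O[Si](C)(C)C(C)(C)C)cc(C)c2O1
F6 | step 10 | 3-[(2S)-6-(TBS-oxy)-2,8-dimethyl-2H-chromen-2-yl]propanal | O=CCC[C@@]1(C)C=Cc2cc(O[Si](C)(C)C(C)(C)C)cc(C)c2O1
F7 | step 17 | (2S)-6-(TBS-oxy)-2-[(3E,8S)-8-hydroxy-4,8,12-trimethyltrideca-3,11-dien-6-ynyl]-2,8-dimethyl-2H-chromene | CC(C)=CCC[C@](C)(O)C#CC/C(C)=C/CC[C@@]1(C)C=Cc2cc(O[Si](C)(C)C(C)(C)C)cc(C)c2O1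
F8 | step 6 | racemic methyl 2-[6-(TBS-oxy)-2,8-dimethylchroman-2-yl]acetate | COC(=O)CC1(C)CCc2cc(O[Si](C)(C)C(C)(C)C)cc(C)c2O1
F9 | step 6 | racemic 2-(6-hydroxy-2,8-dimethylchroman-2-yl)acetic acid | OC(=O)CC1(C)CCc2cc(O)cc(C)c2O1
F10 | step 6 | (R)-1-phenylethylammonium salt of 2-[(2R)-6-hydroxy-2,8-dimethylchroman-2-yl]acetic acid | OC(=O)C[C@@]1(C)CCc2cc(O)cc(C)c2O1.C[C@@H](N)c1ccccc1
F11 | step 6 | 2-[(2R)-6-hydroxy-2,8-dimethylchroman-2-yl]acetic acid | OC(=O)C[C@@]1(C)CCc2cc(O)cc(C)c2O1
F12 | step 6 | methyl 2-[(2R)-6-hydroxy-2,8-dimethylchroman-2-yl]acetate | COC(=O)C[C@@]1(C)CCc2cc(O)cc(C)c2O1
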